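**Plan**
Locants: ring A (five-membered) is C1, C2, C3, C4 (methyl), C5. Ring B (seven-membered) is C1, C10 (=CH2), C9 (OH), C8, C7, C6 (OH), C5. The chain leaves C7 as C11 (methyl), C12 (OAc), C13, C14 (OH), C15 (isopropenyl carbon).
Cuts, in retrosynthetic order: C12–C13 (aldol); C10=CH2 and C9–O (ketone chemistry); C3=C4 (metathesis); C1–C2 and C4–C5 (enolate allylation, cuprate addition); one C–O bond of an oxygen bridge; last, C6–C7 and C8–C9 together.
The double cut is possible because ring B holds C10 (a masked ketone) beside oxygenated C9, and a second oxygen on C6 lies 1,4 to C9 across C8–C7. With one oxygen spanning C6 and C9 and an enone C10(=O)–C1=C5, ring B is an 8-oxabicyclo[3.2.1]oct-3-en-2-one, the (5+2) adduct of 3-oxidopyrylium with an acrylate whose carbonyl carbon is C11.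
Forward order: ring B forms first, as the carbocycle of the bridged adduct. The C11–C12 stub is grown on the rigid bicycle, the bridge is opened, ring A is annulated, C9/C10 are finished, and C13–C15 are joined last.
Stereochemistry: C6/C7 come from the exo adduct, made a single enantiomer through a lactate ester. C11 comes from hydroboration on the bicycle. C5, C1 and C9 are relayed from C6/C7. C12 is set by (+)-Ipc2BCl and C14 by the (S)-CBS catalyst.

Key step: step 4

Remark: the SMILES is read as 1S,5R,6S,7R,9S,11S,12S,14R, that is H1 anti to H5 (trans-fused rings), O6 cis to C11, O9 trans to O6, and C11-methyl/O12 and O12/O14 both syn in the zigzag chain; because a C6–O–C9 bridge can only be cis, the C9–O bond of the adduct is sacrificial and O9 is put back later from the other face.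

Step 1
Reactants: 1 furfuryl alcohol
Product: 2 6-hydroxy-2H-pyran-3(6H)-one (racemic hemiacetal)
Conditions: mCPBA, CH2Cl2, 0 °C → rt
Reagents that add atoms: mCPBA (3-chloroperoxybenzoic acid), O=C(OO)c1cccc(Cl)c1
Why: Achmatowicz oxidative ring expansion, in which the peracid oxidises the electron-rich furan to a cis-enedione that recloses through the carbinol oxygen to the pyranone hemiacetal, whose racemic centre is erased when the ylide forms in step 4.

Step 2
Reactants: 2 6-hydroxy-2H-pyran-3(6H)-one
Product: 3 6-acetoxy-2H-pyran-3(6H)-one (racemic)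
Conditions: Ac2O, pyridine, CH2Cl2, 0 °C
Reagents that add atoms: acetic anhydride, CC(=O)OC(C)=O
Why: O-acetylation of the hemiacetal installs the leaving group for ylide formation, pyridine at 0 °C being too weak a base to start that elimination.

Step 3
Reactants: 4 ethyl (S)-lactate; 5 acryloyl chloride
Product: 6 (S)-1-ethoxy-1-oxopropan-2-yl acrylate
Conditions: Et3N, CH2Cl2, 0 °C
Reagents that add atoms: none
Why: Acylation of a secondary alcohol by an acid chloride with Et3N as HCl scavenger, which does not touch the lactate stereocentre.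

Step 4
Reactants: 3 6-acetoxy-2H-pyran-3(6H)-one; 6 (S)-1-ethoxy-1-oxopropan-2-yl acrylate (excess)
Product: 8 (S)-1-ethoxy-1-oxopropan-2-yl (1R,5R,6S)-2-oxo-8-oxabicyclo[3.2.1]oct-3-ene-6-carboxylate (exo ester; bicycle C1/C5/C6 = target C9/C6/C7), via 3-oxidopyrylium ylide 7 (not isolated)
Conditions: Et3N (slow addition), CH2Cl2, rt; chromatography, crystallisation
Reagents that add atoms: none
Why: Et3N enolises 3 towards its CH2 group and acetate leaves, giving the planar 3-oxidopyrylium 7, a carbonyl ylide across the ring oxygen whose two termini (future C9 and C6) add suprafacially to the C=C of 6 in a concerted, thermally allowed six-electron process. The closest known reaction type is the oxidopyrylium–alkene (5+2) cycloaddition of this same acetoxypyranone with acrylic dipolarophiles, and lactate acrylates have served in the same way with 3-oxidopyridinium betaines. Ring B closes as the seven-membered carbocycle of the bicycle by intermolecular cycloaddition, C6–C7 and C8–C9 forming in one event (the tetrahydrofuran ring O–C6–C7–C8–C9 closes at the same moment), so no end-to-end cyclisation is involved. C6 and C9 are tied cis by the bridging oxygen, C7 follows from the exo orientation of the bulky ester (cis to the bridge, turned away from the enone bridge), and the absolute sense rests on the (S)-lactate, which makes the two exo adducts diastereomers so that 8 can be taken pure. The step needs regioselectivity, secured by the polarisation of 7 (its nucleophilic carbon next to the oxido group, future C9, bonds to the electrophilic CH2 of the acrylate, so C11 ends on C7 beside C6), and chemoselectivity over ylide dimerisation, secured by excess 6 and slow addition of base.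

Step 5
Reactants: 8 exo lactate ester adduct
Product: 9 endo allylic alcohol: the C10 ketone of 8 reduced to the (10R) carbinol, OH on the face away from the oxygen bridge, both esters intact
Conditions: NaBH4, CeCl3·7H2O, MeOH, −78 °C
Reagents that add atoms: none
Why: Luche 1,2-reduction masks the enone as an allylic alcohol so that the ester can be worked on, hydride arriving from the exo face beside the oxygen bridge to give the endo alcohol, a centre that is erased again in step 10.

Step 6
Reactants: 9 endo allylic alcohol
Product: 10 Weinreb amide: exo C7–C(=O)N(OMe)Me on the 8-oxabicyclo[3.2.1]oct-3-en-2-endo-ol core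
Conditions: MeNHOMe·HCl, iPrMgCl, THF, −20 → 0 °C
Reagents that add atoms: N,O-dimethylhydroxylamine hydrochloride, CNOC.Cl
Why: Weinreb aminolysis with the magnesium amide displaces the activated lactate alkoxide and so removes the auxiliary, while C7 stays in the thermodynamically preferred exo configuration.

Step 7
Reactants: 10 Weinreb amide
Product: 11 exo methyl ketone (C7–C11(=O)CH3) on the same bicyclic allylic alcohol
Conditions: MeMgBr, THF, 0 °C
Reagents that add atoms: methylmagnesium bromide, C[Mg]Br
Why: Weinreb ketone synthesis, in which the chelated tetrahedral adduct stops the Grignard addition at the ketone stage, one further equivalent of MeMgBr being spent on the free hydroxyl group.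

Step 8
Reactants: 11 exo methyl ketone
Product: 12 exo isopropenyl compound (C7–C11(=CH2)CH3) on the same bicyclic allylic alcohol
Conditions: Ph3PCH3Br, KOtBu, THF, 0 °C → rt
Reagents that add atoms: methyltriphenylphosphonium bromide, C[P+](c1ccccc1)(c1ccccc1)c1ccccc1.[Br-]
Why: Wittig methylenation of an unhindered methyl ketone, in which passing enolisation at C7 does no harm because the exo epimer is the stable one.

Step 9
Reactants: 12 exo isopropenyl compound
Product: 14 (11S)-diol: exo C7–CH(CH3)CH2OH plus the endo C10 allylic alcohol, via bis-9-BBN adduct 13 (not isolated)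
Conditions: 9-BBN, THF, 0 °C → rt; then NaOH, H2O2, 0 °C
Reagents that add atoms: hydrogen peroxide, OO
Why: Brown hydroboration–oxidation, in which 9-BBN takes the 1,1-disubstituted alkene far faster than the ring cis-alkene flanked by two oxygenated carbons, and in the staggered rotamer with the endo C7–H inside (eclipsing C11=CH2) the borane comes from the side of the C8 methylene, anti to the more encumbered bridgehead C6, which places H on C11 so as to give 11S.

Step 10
Reactants: 14 (11S)-diol
Product: 15 hydroxy enone: 8-oxabicyclo[3.2.1]oct-3-en-2-one with the exo (S)-1-hydroxypropan-2-yl group on C7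
Conditions: MnO2, CH2Cl2, rt
Reagents that add atoms: none
Why: MnO2 oxidises only the allylic alcohol, so the C10 enone returns and the saturated primary alcohol is left alone.

Step 11
Reactants: 15 hydroxy enone
Product: 16 (4R,5R)-4-hydroxy-5-[(2S)-1-hydroxypropan-2-yl]cyclohept-2-en-1-one (ring carbons 1–5 = target C10, C1, C5, C6, C7; OH and side chain cis)
Conditions: SmI2, THF–MeOH, −78 °C
Reagents that add atoms: none
Why: SmI2 reduction of an α-alkoxy ketone, in which two electrons enter the C10 carbonyl, the C9–O bond (held almost parallel to the carbonyl π system and strained by the bridge) leaves as the C6 alkoxide and MeOH protonates the samarium enolate at C9, so the wrongly configured C9–O bond is removed while C6 and C7 are untouched.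

Step 12
Reactants: 16 ring-opened diol enone
Product: 17 bis(triethylsilyl) ether of 16 (O6 and O12 silylated)
Conditions: TESCl, imidazole, DMAP (cat.), DMF, 0 °C → rt
Reagents that add atoms: chlorotriethylsilane, CC[Si](Cl)(CC)CC
Why: Standard silylation of both hydroxyl groups, the C6 silyl ether serving to steer the next step and the primary one as the handle for step 19.

Step 13
Reactants: 17 bis(triethylsilyl) ether enone; 18 isopropenylmagnesium bromide
Product: 19 trimethylsilyl enol ether C10(OTMS)=C1 carrying the new C5 isopropenyl group trans to O6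
Conditions: CuBr·SMe2 (20 mol %), TMSCl, DMPU, THF, −78 °C
Reagents that add atoms: chlorotrimethylsilane, C[Si](C)(C)Cl
Why: Copper-catalysed, TMSCl-accelerated conjugate addition of a Grignard reagent, in which the isopropenyl group reaches C5 anti to the C6 silyloxy group and the C7 side chain (both on the same face), as is usual for 4-silyloxy cycloalkenones, and the enolate is trapped regiospecifically as its silyl ether.

Step 14
Reactants: 19 trimethylsilyl enol ether; 20 allyl iodide
Product: 22 cycloheptanone with C1 allyl trans to C5 isopropenyl (C5 isopropenyl trans to O6; O6 cis to the C7 chain), via lithium enolate 21 (not isolated)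
Conditions: MeLi, THF, 0 °C; then 20, DMPU, −78 → −20 °C
Reagents that add atoms: none
Why: Cleavage of the silyl enol ether with MeLi releases the regiodefined lithium enolate, which is alkylated (SN2) by allyl iodide from the face of C1 anti to the neighbouring C5 isopropenyl group, giving the 1,5-trans product that is also the more stable epimer.

Step 15
Reactants: 22 allyl isopropenyl cycloheptanone
Product: 23 trans-fused hydroazulenone: ring A closed with C3=C4(CH3), C10 ketone, O6 and O12 as triethylsilyl ethers
Conditions: second-generation Grubbs catalyst (H2IMes)(PCy3)Cl2Ru=CHPh (5 mol %), CH2Cl2, 40 °C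
Reagents that add atoms: none
Why: Ring-closing metathesis starts at the monosubstituted allyl alkene and closes five-membered ring A onto the gauche, diequatorial isopropenyl group with loss of ethene, under neutral conditions that leave the trans relation at C1/C5 intact.

Step 16
Reactants: 23 trans-fused hydroazulenone
Product: 25 (9S)-α-hydroxy ketone (O9 trans to O6), via potassium enolate 24 (not isolated)
Conditions: KN(SiMe3)2, THF, −78 °C; 2-(phenylsulfonyl)-3-phenyloxaziridine, −78 °C; AcOH
Reagents that add atoms: 2-(phenylsulfonyl)-3-phenyloxaziridine, O=S(=O)(c1ccccc1)N1OC1c1ccccc1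
Why: Davis enolate hydroxylation, in which the bulky amide base removes a proton kinetically from the C9 methylene and not the ring-fusion C1–H, and the oxaziridine attacks the enolate face opposite to the C6 silyl ether and to the C7 side chain (pseudo-axial on that face once ring A is fused trans-diequatorially), so that O9 ends trans to O6.

Step 17
Reactants: 25 (9S)-α-hydroxy ketone
Product: 26 C9 tert-butyldimethylsilyl ether of 25
Conditions: TBSOTf, 2,6-lutidine, CH2Cl2, −78 → 0 °C
Reagents that add atoms: tert-butyldimethylsilyl triflate, CC(C)(C)[Si](C)(C)OS(=O)(=O)C(F)(F)F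
Why: A silyl triflate with a hindered pyridine base caps the α-ketol quickly at low temperature and so blocks ketol shift and epimerisation.

Step 18
Reactants: 26 α-silyloxy ketone
Product: 27 exocyclic alkene C10=CH2 (O9 TBS; O6 and O12 TES)
Conditions: Cp2TiMe2, toluene, 70 °C
Reagents that add atoms: dimethyltitanocene Cp2TiMe2, [CH3-].[CH3-].[Ti+4].c1cc[cH-]c1.c1cc[cH-]c1
Why: Petasis methylenation, whose carbene Cp2Ti=CH2 is non-basic and so converts the hindered, enolisable C10 ketone into the alkene without disturbing C1 or C9.

Step 19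
Reactants: 27 tris-silyl ether
Product: 28 (11S)-aldehyde C12HO (O9 TBS, O6 TES retained)
Conditions: (COCl)2, DMSO, CH2Cl2, −78 → −40 °C; Et3N, −78 → 0 °C
Reagents that add atoms: none
Why: Known direct Swern oxidation of primary triethylsilyl ethers, in which the chlorosulfonium salt attacks only the least hindered silyl ether oxygen, so deprotection and oxidation are one operation, and the cold addition of base keeps the C11 stereocentre.

Step 20
Reactants: 28 (11S)-aldehyde; 29 3-methylbut-3-en-2-one
Product: 32 (12S)-β-hydroxy enone C12(OH)–C13H2–C14(=O)–C15(=CH2)CH3, via boron enolate 30 (not isolated), via boron aldolate 31 (not isolated)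
Conditions: 29, (+)-Ipc2BCl, Et3N, Et2O, 0 °C; 28, −78 → −20 °C; H2O2, MeOH, pH 7 buffer, 0 °C
Reagents that add atoms: none
Why: Ipc2BCl-mediated boron aldol reaction of a methyl ketone, in which the only possible enolate 30 carries isopinocampheyl ligands that direct attack to the aldehyde face giving the (12S) carbinol, the same face that Felkin–Anh control by C11 favours (11,12-syn), so reagent and substrate are matched.

Step 21
Reactants: 32 (12S)-β-hydroxy enone
Product: 33 (12S)-acetate of 32
Conditions: Ac2O, pyridine, DMAP (cat.), CH2Cl2, 0 °C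
Reagents that add atoms: acetic anhydride, CC(=O)OC(C)=O
Why: DMAP-catalysed acetylation, kept cold and short to avoid β-elimination, puts the acetate on O12 while it is the only free hydroxyl group.

Step 22
Reactants: 33 β-acetoxy enone
Product: 34 (14R)-allylic alcohol (12,14-syn), O9 TBS and O6 TES still in place
Conditions: (S)-2-methyl-CBS-oxazaborolidine, catecholborane, toluene, −78 °C
Reagents that add atoms: none
Why: Corey–Bakshi–Shibata reduction, in which the (S)-catalyst binds the ketone with the branched isopropenyl group as the large and the C13 methylene as the small substituent and delivers hydride 1,2 to give the (14R) alcohol, catecholborane at −78 °C leaving alkenes and acetate alone.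

Step 23
Reactants: 34 bis-silyl ether
Product: 35 target CNP0281601.4
Conditions: HF·pyridine, pyridine, THF, 0 °C → rt
Reagents that add atoms: none
Why: Buffered acidic fluoride cleaves both silyl ethers, and the non-basic medium avoids acetyl migration from O12 to O14 and ionisation of the two allylic alcohols.

**Compound list**
1 | furfuryl alcohol | OCc1ccco1 | starting material
2 | 6-hydroxy-2H-pyran-3(6H)-one (racemic) | OC1OCC(=O)C=C1 | intermediate
3 | 6-acetoxy-2H-pyran-3(6H)-one (racemic) | CC(=O)OC1OCC(=O)C=C1 | intermediate
4 | ethyl (S)-lactate | CCOC(=O)[C@H](C)O | starting material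
5 | acryloyl chloride | C=CC(Cl)=O | starting material
6 | (S)-1-ethoxy-1-oxopropan-2-yl acrylate | C=CC(=O)O[C@@H](C)C(=O)OCC | intermediate
7 | 3-oxidopyrylium ylide | [O-]c1c[o+]ccc1 | intermediate
8 | (S)-1-ethoxy-1-oxopropan-2-yl (1R,5R,6S)-2-oxo-8-oxabicyclo[3.2.1]oct-3-ene-6-exo-carboxylate | O=C1C=C[C@@H]2[C@@H](C(=O)O[C@@H](C)C(=O)OCC)C[C@H]1O2 | intermediate
9 | endo (10R) allylic alcohol of 8 | O[C@@H]1C=C[C@@H]2[C@@H](C(=O)O[C@@H](C)C(=O)OCC)C[C@H]1O2 | intermediate
10 | exo Weinreb amide | O[C@@H]1C=C[C@@H]2[C@@H](C(=O)N(C)OC)C[C@H]1O2 | intermediate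
11 | exo methyl ketone | O[C@@H]1C=C[C@@H]2[C@@H](C(C)=O)C[C@H]1O2 | intermediate
12 | exo isopropenyl compound | O[C@@H]1C=C[C@@H]2[C@@H](C(C)=C)C[C@H]1O2 | intermediate
13 | bis-9-BBN adduct (C12–B and O10–B) | B1(C2CCCC1CCC2)O[C@@H]3C=C[C@@H]4[C@@H]([C@H](C)CB5C6CCCC5CCC6)C[C@H]3O4 | intermediate
14 | (11S)-diol | O[C@@H]1C=C[C@@H]2[C@@H]([C@H](C)CO)C[C@H]1O2 | intermediate
15 | bicyclic hydroxy enone | O=C1C=C[C@@H]2[C@@H]([C@H](C)CO)C[C@H]1O2 | intermediate
16 | (4R,5R)-4-hydroxy-5-[(2S)-1-hydroxypropan-2-yl]cyclohept-2-en-1-one | OC[C@@H](C)[C@H]1CCC(=O)C=C[C@H]1O | intermediate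
17 | bis(triethylsilyl) ether of 16 | CC[Si](CC)(CC)OC[C@@H](C)[C@H]1CCC(=O)C=C[C@H]1O[Si](CC)(CC)CC | intermediate
18 | isopropenylmagnesium bromide | CC(=C)[Mg]Br | starting material
19 | trimethylsilyl enol ether with C5 isopropenyl trans to O6 | CC[Si](CC)(CC)OC[C@@H](C)[C@H]1CCC(O[Si](C)(C)C)=C[C@H](C(C)=C)[C@H]1O[Si](CC)(CC)CC | intermediate
20 | allyl iodide | C=CCI | starting material
21 | lithium enolate | CC[Si](CC)(CC)OC[C@@H](C)[C@H]1CCC([O-])=C[C@H](C(C)=C)[C@H]1O[Si](CC)(CC)CC.[Li+] | intermediate
22 | 1,5-trans allyl isopropenyl cycloheptanone | CC[Si](CC)(CC)OC[C@@H](C)[C@H]1CCC(=O)[C@@H](CC=C)[C@H](C(C)=C)[C@H]1O[Si](CC)(CC)CC | intermediate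
23 | trans-fused hydroazulenone | CC[Si](CC)(CC)OC[C@@H](C)[C@H]1CCC(=O)[C@H]2CC=C(C)[C@@H]2[C@H]1O[Si](CC)(CC)CC | intermediate
24 | potassium enolate (C9=C10) | CC[Si](CC)(CC)OC[C@@H](C)[C@H]1CC=C([O-])[C@H]2CC=C(C)[C@@H]2[C@H]1O[Si](CC)(CC)CC.[K+] | intermediate
25 | (9S)-α-hydroxy ketone | CC[Si](CC)(CC)OC[C@@H](C)[C@H]1C[C@H](O)C(=O)[C@H]2CC=C(C)[C@@H]2[C@H]1O[Si](CC)(CC)CC | intermediate
26 | C9 TBS ether of 25 | CC[Si](CC)(CC)OC[C@@H](C)[C@H]1C[C@H](O[Si](C)(C)C(C)(C)C)C(=O)[C@H]2CC=C(C)[C@@H]2[C@H]1O[Si](CC)(CC)CC | intermediate
27 | C10 exocyclic alkene | CC[Si](CC)(CC)OC[C@@H](C)[C@H]1C[C@H](O[Si](C)(C)C(C)(C)C)C(=C)[C@H]2CC=C(C)[C@@H]2[C@H]1O[Si](CC)(CC)CC | intermediate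
28 | (11S)-C12 aldehyde | O=C[C@@H](C)[C@H]1C[C@H](O[Si](C)(C)C(C)(C)C)C(=C)[C@H]2CC=C(C)[C@@H]2[C@H]1O[Si](CC)(CC)CC | intermediate
29 | 3-methylbut-3-en-2-one | CC(=O)C(C)=C | starting material
30 | diisopinocampheylboron enolate of 29 | C=C(C)C(=C)OB([C@H]1C[C@H]2C[C@@H]([C@@H]1C)C2(C)C)[C@H]1C[C@H]2C[C@@H]([C@@H]1C)C2(C)C | intermediate
31 | boron aldolate | C=C(C)C(=O)C[C@H](OB([C@H]1C[C@H]2C[C@@H]([C@@H]1C)C2(C)C)[C@H]1C[C@H]2C[C@@H]([C@@H]1C)C2(C)C)[C@@H](C)[C@H]1C[C@H](O[Si](C)(C)C(C)(C)C)C(=C)[C@H]2CC=C(C)[C@@H]2[C@H]1O[Si](CC)(CC)CC | intermediate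
32 | (12S)-β-hydroxy enone | C=C(C)C(=O)C[C@H](O)[C@@H](C)[C@H]1C[C@H](O[Si](C)(C)C(C)(C)C)C(=C)[C@H]2CC=C(C)[C@@H]2[C@H]1O[Si](CC)(CC)CC | intermediate
33 | (12S)-β-acetoxy enone | C=C(C)C(=O)C[C@H](OC(C)=O)[C@@H](C)[C@H]1C[C@H](O[Si](C)(C)C(C)(C)C)C(=C)[C@H]2CC=C(C)[C@@H]2[C@H]1O[Si](CC)(CC)CC | intermediate
34 | (14R)-allylic alcohol, bis-silyl ether of the target | C=C(C)[C@H](O)C[C@H](OC(C)=O)[C@@H](C)[C@H]1C[C@H](O[Si](C)(C)C(C)(C)C)C(=C)[C@H]2CC=C(C)[C@@H]2[C@H]1O[Si](CC)(CC)CC | intermediate
35 | CNP0281601.4 | C=C(C)[C@H](O)C[C@H](OC(C)=O)[C@@H](C)[C@H]1C[C@H](O)C(=C)[C@H]2CC=C(C)[C@@H]2[C@H]1O | target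

**Step count**
- Total steps: 23.
- Longest linear sequence: 22 steps (1, 2 and 4–23 from furfuryl alcohol). Step 3 is a one-step side branch.

**Steps most likely to fail**

Step 4.
- What may go wrong: a weak facial bias of the uncatalysed lactate acrylate, an unfavourable exo/endo partition at C7, a hard separation of the diastereomers, and loss of ylide by dimerisation.
- Fallback (sets out from 3, comes back at 10): induction is given up for resolution. Acetoxypyranone 3 and methyl acrylate under the conditions of step 4 should give the racemic exo methyl ester F1. With no second base-sensitive stereocentre in the molecule, the exo/endo mixture at C7 can now be equilibrated with DBU. Luche reduction gives the racemic endo allylic alcohol F2. A lipase (Pseudomonas cepacia lipase, vinyl acetate, MTBE) should, by the empirical size rule for secondary alcohols, acetylate the (10R) enantiomer to the acetate F3, which is separated from the unreacted antipode. The conditions of step 6 turn the methyl ester of F3 into the Weinreb amide and strip the acetate, which gives 10.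

Step 9.
- What may go wrong: low or reversed facial selectivity of the hydroboration at the freely rotating isopropenyl group, which would erode C11.
- Fallback (sets out from 10, comes back at 14): C11 is set by a chiral catalyst instead of by the substrate. iBu2AlH reduces Weinreb amide 10 to the exo aldehyde F4, and Wittig methylenation gives the vinyl compound F5. Zirconium-catalysed asymmetric carboalumination then adds methyl to C11 and aluminium to C12 of the only monosubstituted alkene, giving the alane F6. The conditions are Me3Al and bis(1-neomenthylindenyl)zirconium dichloride, (+)-(NMI)2ZrCl2, in CH2Cl2; this is the antipode of the catalyst that turns 1-alkenes into (R)-2-methylalkan-1-ols. O2 oxidises F6 to diol 14.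

Step 11.
- What may go wrong: after electron transfer to the enone, the vinylogous C6–O bond may be lost instead of the C9–O bond, or the enone may be over-reduced.
- Fallback (sets out from 15, comes back at 17): the enone is first taken out of conjugation. Et3N-catalysed conjugate addition of thiophenol to 15 should give the 5-exo-phenylthio ketone F7. In this saturated α-alkoxy ketone, SmI2 in THF–MeOH can break only C9–O and should give the ring-opened thio diol F8. TESCl and imidazole give the bis(triethylsilyl) ether F9, and one equivalent of mCPBA at −78 °C gives the sulfoxide F10. Warming with CaCO3 in toluene brings about syn elimination towards the acidified C1–H, which restores the C1=C5 enone of 17.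

**Further compounds**
F1 | step 4 | methyl 2-oxo-8-oxabicyclo[3.2.1]oct-3-ene-6-exo-carboxylate (racemate, needed enantiomer drawn) | O=C1C=C[C@@H]2[C@@H](C(=O)OC)C[C@H]1O2
F2 | step 4 | methyl 2-endo-hydroxy-8-oxabicyclo[3.2.1]oct-3-ene-6-exo-carboxylate (racemate, needed enantiomer drawn) | O[C@@H]1C=C[C@@H]2[C@@H](C(=O)OC)C[C@H]1O2
F3 | step 4 | (10R)-acetate of F2, single enantiomer | CC(=O)O[C@@H]1C=C[C@@H]2[C@@H](C(=O)OC)C[C@H]1O2
F4 | step 9 | exo C7 carbaldehyde of the bicyclic allylic alcohol | O[C@@H]1C=C[C@@H]2[C@@H](C=O)C[C@H]1O2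
F5 | step 9 | exo C7 vinyl compound | O[C@@H]1C=C[C@@H]2[C@@H](C=C)C[C@H]1O2
F6 | step 9 | (11S)-C12 dimethylalane, O10 as dimethylaluminium alkoxide | C[Al](C)O[C@@H]1C=C[C@@H]2[C@@H]([C@H](C)C[Al](C)C)C[C@H]1O2
F7 | step 11 | 5-exo-phenylthio ketone | O=C1C[C@@H](Sc3ccccc3)[C@@H]2[C@@H]([C@H](C)CO)C[C@H]1O2
F8 | step 11 | ring-opened thio diol | OC[C@@H](C)[C@H]1CCC(=O)C[C@@H](Sc2ccccc2)[C@H]1O
F9 | step 11 | bis(triethylsilyl) ether of F8 | CC[Si](CC)(CC)OC[C@@H](C)[C@H]1CCC(=O)C[C@@H](Sc2ccccc2)[C@H]1O[Si](CC)(CC)CC
F10 | step 11 | sulfoxide of F9 (sulfur configuration open) | CC[Si](CC)(CC)OC[C@@H](C)[C@H]1CCC(=O)C[C@@H](S(=O)c2ccccc2)[C@H]1O[Si](CC)(CC)CC
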